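Start at late times and read backward. In the readings of the south-east and north-east runs, the unconverted share of the charge, u, falls by about a steady factor per minute, and the two runs fall alike within the scatter.

the same everywhere: free catalyst 5.00 mM

| charge | starting material | time |
|---|---|---|
| south-east | 50.0 mM |  |
| north-east | 75.0 mM |  |
| south-west | 20.0 mM | 77 min |

- south-east run (time / min: [product] / mM): 5.9: 2.0; 18: 7.6; 34: 16.0; 54: 25.3; 77: 32.5
- north-east run (time / min: [product] / mM): 5.9: 3.3; 18: 11.0; 34: 23.5; 54: 38.0; 77: 47.7

(readings scatter by 0.5 mM)

- Overall: starting material -> product, with free catalyst as catalyst.
- Constant volume, constant temperature.
- An order is taken over about fifteen percent of the charge, up and down.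

- the exponent of [starting material] in the starting rate at the charge of the south-east run (at the point where two percent of the starting material have become product) (one fixed amount of product, the same in the runs compared)
- product in the south-west run at 77 min, as a share of the starting material charged
- which of these the readings show (the product kills the catalyst / an uncatalysed path runs beside / nothing beyond the main steps / the catalyst wakes slowly / the catalyst dies in pairs / a little impurity takes part of the catalyst at once)

Take the fall of −ln u from 34 min to 77 min in both runs and average it. This is my own reckoning. It gives the late clock, a pseudo-first-order constant:

κ = 0.0151 min⁻¹

Run that line back to u = 1. It lands after the start, at the wake time L, the delay of a run behind its late clock (the induction period):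

L = 8.79 min

Read this delay as a catalyst that wakes slowly, with awake share a = 1 − exp(−t/L). Now climb the ladder.

Shortest rung: on this curve, the share made grows at first with the square of the time. So my estimate puts the south-east run at 2% at

t = 4.82 min

This is shorter than L, and a is 42.2% there.

Middle rung: L itself. At 34 min, the curve leaves 2.09% still asleep.

Longest rung: 66.2 min, the late clock's time, longer than L.

Compare charges at one fixed amount of product and the same free catalyst. On this curve a larger charge of starting material gets there sooner, as the inverse square root of the charge, and so less awake. With x = t/L = 0.549:

order = 1 − 0.5·x/(exp x − 1) = 0.625

For the south-west run, use the same clock: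

share = 1 − exp(−κ(t − L)) = 64.3%

The forecast gives order 0.97, share 65.5%, and the catalyst wakes slowly. Its ground for the order: “The ratio of product between runs is about 1.5, equal to the charge ratio, so the order in starting material is close to 1”. My order differs from it; my share and reading stand close to it.

The flask gives order 0.65 at the south-east charge, a south-west share of 64.7%, and the catalyst wakes slowly.

2 active catalyst ⇌ catalyst dimer, settled at all times (64.00 L mol⁻¹); active catalyst + starting material → product + active catalyst (4.332 L mol⁻¹ min⁻¹); free catalyst → active catalyst (0.1128 min⁻¹) At that fixed amount the north-east run goes at 0.47 mM min⁻¹ and the south-east run at 0.36 mM min⁻¹, a ratio of 1.3 for a charge ratio of 1.50. Apply L to the north-east run. It reaches that amount at 3.94 min, with a at 36.1%, so L gives a rate ratio of 1.28.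

(All runs were computed on assumed constants, and the scatter is random.)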